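## Retrosynthetic overview

1. Last bond: the aryl ether C–O (Mitsunobu) between fragment B, 7-hydroxy-8-methoxycoumarin, and fragment A, the epoxy alcohol that carries the trans-methyl lactone.
2. Fragment A: oxirane from the E-allylic alcohol (Sharpless epoxidation, D-tartrate); C3 methyl by anti alkylation of the lactone enolate; lactone from a butenolide closed by ring-closing metathesis of the acrylate of a vinyl carbinol.
3. The vinyl carbinol with its E-trisubstituted alkene comes from Negishi carboalumination/hydroxymethylation of (R)-hex-1-en-5-yn-3-ol, itself made from (R)-epichlorohydrin, ethynyltrimethylsilane and a sulfonium ylide.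
4. Fragment B: the pyranone ring is closed by ring-closing metathesis of a 2-vinylaryl acrylate made from 2-methoxyresorcinol (formylation, 4-O-PMB, Wittig, acryloylation).
5. Ring order: in A the butenolide (then saturated lactone) before the oxirane; in B the pyranone on the purchased benzene ring; the branches meet in the last step.

Assumption: only skeleton-bearing compounds are numbered; reagents such as n-BuLi, Me3Al, acryloyl chloride or MeI are named on the reagent lines.

## Route

**Fragment A (steps 1–11)**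

Step 1
Reactants: 1 (2R)-2-(chloromethyl)oxirane [(R)-epichlorohydrin]; 2 ethynyltrimethylsilane
Product: 4 (2R)-1-chloro-5-(trimethylsilyl)pent-4-yn-2-ol, via lithium (trimethylsilyl)acetylide 3 (not isolated)
Conditions: 2, n-BuLi, THF, −78 °C; BF3·OEt2, then 1, −78 °C; aq. work-up
Reagents that add atoms: none
Why: Yamaguchi–Hirao alkynylation: the BF3-activated epoxide is opened by the acetylide at its unhindered CH2 (SN2), so the C–Cl bond and the stereocentre of 1 are untouched.

Step 2
Reactants: 4 (2R)-1-chloro-5-(trimethylsilyl)pent-4-yn-2-ol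
Product: 6 (3R)-6-(trimethylsilyl)hex-1-en-5-yn-3-ol, via alkynyl epoxide 5 (not isolated)
Conditions: Me3S+ I− (4 equiv), n-BuLi (3.8 equiv), THF, −20 °C to rt; aq. work-up
Reagents that add atoms: trimethylsulfonium iodide, C[S+](C)C.[I-]
Why: The alkoxide closes the terminal epoxide (intramolecular Williamson), dimethylsulfonium methylide opens it at CH2 and the betaine eliminates Me2S (one-carbon epoxide-to-allylic-alcohol homologation); the carbinol centre is not involved.

Step 3
Reactants: 6 (3R)-6-(trimethylsilyl)hex-1-en-5-yn-3-ol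
Product: 7 (3R)-hex-1-en-5-yn-3-ol
Conditions: K2CO3 (cat.), MeOH, rt
Reagents that add atoms: none
Why: Methoxide-catalysed protodesilylation of the C(sp)–Si bond; the volatile product is concentrated cold.

Step 4
Reactants: 7 (3R)-hex-1-en-5-yn-3-ol
Product: 9 (2E,5R)-3-methylhepta-2,6-diene-1,5-diol, via alkenylalane 8 (not isolated)
Conditions: Me3Al (3 equiv), Cp2ZrCl2 (0.25 equiv), CH2Cl2, 0 °C to rt; volatiles off; n-BuLi, THF, −78 °C; (CH2O)n, rt; aq. work-up
Reagents that add atoms: trimethylaluminium, C[Al](C)C; formaldehyde (from paraformaldehyde), C=O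
Why: Negishi zirconium-catalysed carboalumination adds Me and Al syn across the terminal alkyne (Me to the internal carbon), and the alkenylalanate adds to formaldehyde with retention, giving only the E-trisubstituted allylic alcohol.

Step 5
Reactants: 9 (2E,5R)-3-methylhepta-2,6-diene-1,5-diol
Product: 10 (3R,5E)-7-{[tert-butyl(dimethyl)silyl]oxy}-5-methylhepta-1,5-dien-3-ol
Conditions: TBSCl (1.05 equiv), imidazole, CH2Cl2, −20 °C
Reagents that add atoms: tert-butyldimethylsilyl chloride, CC(C)(C)[Si](C)(C)Cl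
Why: Sterically controlled O-silylation: the primary allylic hydroxyl reacts far faster than the secondary one.

Step 6
Reactants: 10 (3R,5E)-7-{[tert-butyl(dimethyl)silyl]oxy}-5-methylhepta-1,5-dien-3-ol
Product: 11 (3R,5E)-7-{[tert-butyl(dimethyl)silyl]oxy}-5-methylhepta-1,5-dien-3-yl prop-2-enoate
Conditions: acryloyl chloride, Et3N, CH2Cl2, −20 to 0 °C
Reagents that add atoms: acryloyl chloride, C=CC(=O)Cl
Why: Esterification of the secondary alcohol with an acid chloride; the stereocentre is not touched.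

Step 7
Reactants: 11 (3R,5E)-7-{[tert-butyl(dimethyl)silyl]oxy}-5-methylhepta-1,5-dien-3-yl prop-2-enoate
Product: 12 (5R)-5-[(2E)-4-{[tert-butyl(dimethyl)silyl]oxy}-2-methylbut-2-en-1-yl]furan-2(5H)-one
Conditions: second-generation Grubbs catalyst (H2IMes)(PCy3)Cl2Ru=CHPh (5 mol%), CH2Cl2 (5 mM), 40 °C
Reagents that add atoms: none
Why: Ring-closing metathesis between the vinyl group and the acrylate closes the five-membered butenolide with loss of ethylene; the trisubstituted alkene is too hindered to take part and C5 is untouched.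

Step 8
Reactants: 12 (5R)-5-[(2E)-4-{[tert-butyl(dimethyl)silyl]oxy}-2-methylbut-2-en-1-yl]furan-2(5H)-one
Product: 13 (5S)-5-[(2E)-4-{[tert-butyl(dimethyl)silyl]oxy}-2-methylbut-2-en-1-yl]oxolan-2-one
Conditions: H2 (1 atm), RhCl(PPh3)3 (5 mol%), toluene, rt
Reagents that add atoms: none
Why: Homogeneous hydrogenation with RhCl(PPh3)3 reduces the unhindered disubstituted ring alkene and leaves the trisubstituted allylic alkene (the descriptor changes to S by priority only).

Step 9
Reactants: 13 (5S)-5-[(2E)-4-{[tert-butyl(dimethyl)silyl]oxy}-2-methylbut-2-en-1-yl]oxolan-2-one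
Product: 15 (3R,5S)-5-[(2E)-4-{[tert-butyl(dimethyl)silyl]oxy}-2-methylbut-2-en-1-yl]-3-methyloxolan-2-one, via lithium enolate 14 (not isolated)
Conditions: LiN(iPr)2 (1.1 equiv), THF, −78 °C; MeI (3 equiv), −78 to −40 °C
Reagents that add atoms: iodomethane, CI
Why: Lactone enolate alkylation: MeI approaches the planar enolate anti to the C5 side chain, giving the 3,5-trans (3R) isomer (expected about 8–10:1; the minor cis isomer is removed by chromatography).

Step 10
Reactants: 15 (3R,5S)-5-[(2E)-4-{[tert-butyl(dimethyl)silyl]oxy}-2-methylbut-2-en-1-yl]-3-methyloxolan-2-one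
Product: 16 (3R,5S)-5-[(2E)-4-hydroxy-2-methylbut-2-en-1-yl]-3-methyloxolan-2-one
Conditions: HF·pyridine, pyridine, THF, 0 °C to rt
Reagents that add atoms: none
Why: Fluoride-mediated desilylation under weakly acidic conditions, which cannot epimerise C3 or open the lactone.

Step 11
Reactants: 16 (3R,5S)-5-[(2E)-4-hydroxy-2-methylbut-2-en-1-yl]-3-methyloxolan-2-one
Product: 17 (3R,5S)-5-{[(2R,3R)-3-(hydroxymethyl)-2-methyloxiran-2-yl]methyl}-3-methyloxolan-2-one
Conditions: Ti(OiPr)4 (10 mol%), D-(−)-diethyl tartrate (12 mol%), t-BuOOH, 4 Å MS, CH2Cl2, −20 °C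
Reagents that add atoms: tert-butyl hydroperoxide, CC(C)(C)OO
Why: Sharpless asymmetric epoxidation: with D-(−)-tartrate the E-allylic alcohol is epoxidised on the face that gives the (2R,3R)-oxirane (reagent control, as geraniol gives the 2S,3S epoxide with the L-tartrate); the minor diastereomer is separable.

**Fragment B (steps 12–17)**

Step 12
Reactants: 18 2-methoxybenzene-1,3-diol (2-methoxyresorcinol)
Product: 20 2,4-dihydroxy-3-methoxybenzaldehyde, via aryl iminium chloride 19 (not isolated)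
Conditions: POCl3, DMF, MeCN, 0 °C to rt; then H2O, 50 °C
Reagents that add atoms: N,N-dimethylformamide, CN(C)C=O; water, O
Why: Vilsmeier–Haack formylation at the position ortho to one hydroxyl and para to the other (both such positions are equivalent), followed by hydrolysis of the iminium salt.

Step 13
Reactants: 20 2,4-dihydroxy-3-methoxybenzaldehyde
Product: 21 2-hydroxy-3-methoxy-4-[(4-methoxyphenyl)methoxy]benzaldehyde
Conditions: 4-methoxybenzyl chloride (1.05 equiv), NaHCO3, NaI (cat.), MeCN, 60 °C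
Reagents that add atoms: 4-methoxybenzyl chloride, COc1ccc(CCl)cc1
Why: Williamson etherification with a weak base goes to the more acidic 4-OH, because the 2-OH is tied up in a hydrogen bond to the aldehyde.

Step 14
Reactants: 21 2-hydroxy-3-methoxy-4-[(4-methoxyphenyl)methoxy]benzaldehyde
Product: 22 6-ethenyl-2-methoxy-3-[(4-methoxyphenyl)methoxy]phenol
Conditions: Ph3PCH3Br (2.5 equiv), KOtBu (2.5 equiv), THF, 0 °C to rt; aq. work-up
Reagents that add atoms: methyltriphenylphosphonium bromide, C[P+](c1ccccc1)(c1ccccc1)c1ccccc1.[Br-]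
Why: Wittig methylenation of the salicylaldehyde; excess ylide compensates for the phenoxide formed first.

Step 15
Reactants: 22 6-ethenyl-2-methoxy-3-[(4-methoxyphenyl)methoxy]phenol
Product: 23 6-ethenyl-2-methoxy-3-[(4-methoxyphenyl)methoxy]phenyl prop-2-enoate
Conditions: acryloyl chloride, Et3N, CH2Cl2, 0 °C
Reagents that add atoms: acryloyl chloride, C=CC(=O)Cl
Why: O-acylation of the phenol with an acid chloride.

Step 16
Reactants: 23 6-ethenyl-2-methoxy-3-[(4-methoxyphenyl)methoxy]phenyl prop-2-enoate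
Product: 24 8-methoxy-7-[(4-methoxyphenyl)methoxy]-2H-chromen-2-one
Conditions: second-generation Grubbs catalyst (H2IMes)(PCy3)Cl2Ru=CHPh (5 mol%), CH2Cl2, 40 °C
Reagents that add atoms: none
Why: Ring-closing metathesis of the styrene and the acrylate closes the pyranone ring of the coumarin, driven by loss of ethylene and by the conjugated product.

Step 17
Reactants: 24 8-methoxy-7-[(4-methoxyphenyl)methoxy]-2H-chromen-2-one
Product: 25 7-hydroxy-8-methoxy-2H-chromen-2-one
Conditions: TFA, anisole, CH2Cl2, 0 °C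
Reagents that add atoms: none
Why: Acidolysis of the 4-methoxybenzyl ether; the benzylic cation is trapped by anisole (Friedel–Crafts), and the coumarin and the methyl ether are stable to TFA.

**Union**

Step 18
Reactants: 17 (3R,5S)-5-{[(2R,3R)-3-(hydroxymethyl)-2-methyloxiran-2-yl]methyl}-3-methyloxolan-2-one; 25 7-hydroxy-8-methoxy-2H-chromen-2-one
Product: 26 8-methoxy-7-{[(2R,3R)-3-methyl-3-{[(2S,4R)-4-methyl-5-oxooxolan-2-yl]methyl}oxiran-2-yl]methoxy}-2H-chromen-2-one
Conditions: PPh3, DIAD, THF, 0 °C to rt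
Reagents that add atoms: none
Why: Mitsunobu etherification of the acidic 7-hydroxycoumarin at the primary carbinol carbon; no stereocentre is involved, and the neutral conditions spare the oxirane and both lactones.

## Compound list

1 | (2R)-2-(chloromethyl)oxirane | ClC[C@H]1CO1 | starting material
2 | ethynyltrimethylsilane | C#C[Si](C)(C)C | starting material
3 | lithium (trimethylsilyl)acetylide | [Li]C#C[Si](C)(C)C | intermediate (not isolated)
4 | (2R)-1-chloro-5-(trimethylsilyl)pent-4-yn-2-ol | ClC[C@H](O)CC#C[Si](C)(C)C | intermediate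
5 | trimethyl{3-[(2R)-oxiran-2-yl]prop-1-yn-1-yl}silane | C[Si](C)(C)C#CC[C@@H]1CO1 | intermediate (not isolated)
6 | (3R)-6-(trimethylsilyl)hex-1-en-5-yn-3-ol | C=C[C@H](O)CC#C[Si](C)(C)C | intermediate
7 | (3R)-hex-1-en-5-yn-3-ol | C=C[C@H](O)CC#C | intermediate
8 | [(1E,4R)-4-(dimethylalumanyloxy)-2-methylhexa-1,5-dien-1-yl]dimethylalumane | C=C[C@H](O[Al](C)C)C/C(C)=C/[Al](C)C | intermediate (not isolated)
9 | (2E,5R)-3-methylhepta-2,6-diene-1,5-diol | C=C[C@H](O)C/C(C)=C/CO | intermediate
10 | (3R,5E)-7-{[tert-butyl(dimethyl)silyl]oxy}-5-methylhepta-1,5-dien-3-ol | C=C[C@H](O)C/C(C)=C/CO[Si](C)(C)C(C)(C)C | intermediate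
11 | (3R,5E)-7-{[tert-butyl(dimethyl)silyl]oxy}-5-methylhepta-1,5-dien-3-yl prop-2-enoate | C=C[C@H](OC(=O)C=C)C/C(C)=C/CO[Si](C)(C)C(C)(C)C | intermediate
12 | (5R)-5-[(2E)-4-{[tert-butyl(dimethyl)silyl]oxy}-2-methylbut-2-en-1-yl]furan-2(5H)-one | O=C1C=C[C@@H](C/C(C)=C/CO[Si](C)(C)C(C)(C)C)O1 | intermediate
13 | (5S)-5-[(2E)-4-{[tert-butyl(dimethyl)silyl]oxy}-2-methylbut-2-en-1-yl]oxolan-2-one | O=C1CC[C@@H](C/C(C)=C/CO[Si](C)(C)C(C)(C)C)O1 | intermediate
14 | lithium enolate of 13 | [Li]OC1=CC[C@@H](C/C(C)=C/CO[Si](C)(C)C(C)(C)C)O1 | intermediate (not isolated)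
15 | (3R,5S)-5-[(2E)-4-{[tert-butyl(dimethyl)silyl]oxy}-2-methylbut-2-en-1-yl]-3-methyloxolan-2-one | CC(C)(C)[Si](C)(C)OC/C=C(C)/C[C@@H]1C[C@@H](C)C(=O)O1 | intermediate
16 | (3R,5S)-5-[(2E)-4-hydroxy-2-methylbut-2-en-1-yl]-3-methyloxolan-2-one | OC/C=C(C)/C[C@@H]1C[C@@H](C)C(=O)O1 | intermediate
17 | (3R,5S)-5-{[(2R,3R)-3-(hydroxymethyl)-2-methyloxiran-2-yl]methyl}-3-methyloxolan-2-one | OC[C@H]1O[C@]1(C)C[C@@H]2C[C@@H](C)C(=O)O2 | intermediate
18 | 2-methoxybenzene-1,3-diol | COc1c(O)cccc1O | starting material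
19 | [(2,4-dihydroxy-3-methoxyphenyl)methylidene]dimethylammonium chloride | COc1c(O)ccc(C=[N+](C)C)c1O.[Cl-] | intermediate (not isolated)
20 | 2,4-dihydroxy-3-methoxybenzaldehyde | COc1c(O)ccc(C=O)c1O | intermediate
21 | 2-hydroxy-3-methoxy-4-[(4-methoxyphenyl)methoxy]benzaldehyde | COc1ccc(COc2ccc(C=O)c(O)c2OC)cc1 | intermediate
22 | 6-ethenyl-2-methoxy-3-[(4-methoxyphenyl)methoxy]phenol | COc1ccc(COc2ccc(C=C)c(O)c2OC)cc1 | intermediate
23 | 6-ethenyl-2-methoxy-3-[(4-methoxyphenyl)methoxy]phenyl prop-2-enoate | COc1ccc(COc2ccc(C=C)c(OC(=O)C=C)c2OC)cc1 | intermediate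
24 | 8-methoxy-7-[(4-methoxyphenyl)methoxy]-2H-chromen-2-one | COc1ccc(COc2ccc3ccc(=O)oc3c2OC)cc1 | intermediate
25 | 7-hydroxy-8-methoxy-2H-chromen-2-one | COc1c(O)ccc2ccc(=O)oc12 | intermediate
26 | 8-methoxy-7-{[(2R,3R)-3-methyl-3-{[(2S,4R)-4-methyl-5-oxooxolan-2-yl]methyl}oxiran-2-yl]methoxy}-2H-chromen-2-one | COc1c(OC[C@H]2O[C@]2(C)C[C@@H]2C[C@@H](C)C(=O)O2)ccc2ccc(=O)oc12 | target

## Step count and risks

Total step count: 18.
Longest linear sequence: 12 steps (steps 1–11, then step 18), which is two thirds of 18; fragment B contributes six steps in parallel.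

Steps most likely to fail:

Step 4 (carboalumination and trapping with formaldehyde on a free enynol). The fallback sets out from 7 and replaces the aluminate/formaldehyde addition by a cross-coupling. The same Me3Al/Cp2ZrCl2 carboalumination is quenched with I2 (THF, −30 °C) to give (3R,5E)-6-iodo-5-methylhexa-1,5-dien-3-ol F1. The C1 unit is then attached by Stille coupling with (tributylstannyl)methanol (Pd(PPh3)4, toluene, 90 °C), which comes back to the route at 9.

Step 7 (ring-closing metathesis of the acrylate to the butenolide, which can stall through chelated ruthenium carbenes). The fallback sets out from 10 and builds the lactone by carbonylation instead. Linear-selective hydroformylation of the vinyl group (Rh(acac)(CO)2, Xantphos, CO/H2 1:1, 10 bar, toluene, 70 °C) gives the lactol (5S)-5-[(2E)-4-{[tert-butyl(dimethyl)silyl]oxy}-2-methylbut-2-en-1-yl]oxolan-2-ol F2 as an anomer mixture. Oxidation (PhI(OAc)2, TEMPO cat., CH2Cl2) then comes back to the route at 13.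

Step 9 (the trans:cis ratio of the enolate methylation may be too low). The fallback sets out from 10 and sets the methyl centre by a cis-selective reduction followed by inversion at C5.
- Mitsunobu esterification with methacrylic acid (PPh3, DIAD, THF) inverts the carbinol to (3S,5E)-7-{[tert-butyl(dimethyl)silyl]oxy}-5-methylhepta-1,5-dien-3-yl 2-methylprop-2-enoate F3.
- Ring-closing metathesis (second-generation Grubbs catalyst (H2IMes)(PCy3)Cl2Ru=CHPh, toluene, 80 °C) gives (5S)-5-[(2E)-4-{[tert-butyl(dimethyl)silyl]oxy}-2-methylbut-2-en-1-yl]-3-methylfuran-2(5H)-one F4.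
- NiCl2·6H2O/NaBH4 (MeOH, −20 °C) adds hydrogen anti to the side chain and gives the cis lactone (3R,5R)-5-[(2E)-4-{[tert-butyl(dimethyl)silyl]oxy}-2-methylbut-2-en-1-yl]-3-methyloxolan-2-one F5.
- LiOH (THF/H2O) opens it to (2R,4R,6E)-8-{[tert-butyl(dimethyl)silyl]oxy}-4-hydroxy-2,6-dimethyloct-6-enoic acid F6. Mitsunobu lactonisation (PPh3, DIAD, toluene, high dilution) recloses the ring with inversion at the carbinol carbon and comes back to the route at 15.

## Further compounds

F1 | step 4 | (3R,5E)-6-iodo-5-methylhexa-1,5-dien-3-ol | C=C[C@H](O)C/C(C)=C/I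
F2 | step 7 | (5S)-5-[(2E)-4-{[tert-butyl(dimethyl)silyl]oxy}-2-methylbut-2-en-1-yl]oxolan-2-ol (anomer mixture) | OC1CC[C@@H](C/C(C)=C/CO[Si](C)(C)C(C)(C)C)O1
F3 | step 9 | (3S,5E)-7-{[tert-butyl(dimethyl)silyl]oxy}-5-methylhepta-1,5-dien-3-yl 2-methylprop-2-enoate | C=C[C@@H](OC(=O)C(C)=C)C/C(C)=C/CO[Si](C)(C)C(C)(C)C
F4 | step 9 | (5S)-5-[(2E)-4-{[tert-butyl(dimethyl)silyl]oxy}-2-methylbut-2-en-1-yl]-3-methylfuran-2(5H)-one | O=C1C(C)=C[C@H](C/C(C)=C/CO[Si](C)(C)C(C)(C)C)O1
F5 | step 9 | (3R,5R)-5-[(2E)-4-{[tert-butyl(dimethyl)silyl]oxy}-2-methylbut-2-en-1-yl]-3-methyloxolan-2-one | CC(C)(C)[Si](C)(C)OC/C=C(C)/C[C@H]1C[C@@H](C)C(=O)O1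
F6 | step 9 | (2R,4R,6E)-8-{[tert-butyl(dimethyl)silyl]oxy}-4-hydroxy-2,6-dimethyloct-6-enoic acid | CC(C)(C)[Si](C)(C)OC/C=C(C)/C[C@H](O)C[C@@H](C)C(=O)O
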